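Z has no single time constant in these flasks: its loss rate contains [L], and [L] falls.

- larch: Z 0.0020 M; L 5.00 mM; time 80 s
- alder: Z 0.0020 M; L 12.0 mM; time 80 s

    Z + Q → Z.Q (k1 = 33.6 M⁻¹ s⁻¹)
    Q ⇌ E (K2 = 2.45, k2 = 0.0720 s⁻¹)
    Z → J (k3 = 0.0575 s⁻¹)
    L → G (k4 = 0.187 s⁻¹)
    Z + L → Q (k5 = 12.9 M⁻¹ s⁻¹)
    Z + L → Z.L (k6 = 32.7 M⁻¹ s⁻¹)

- in percentages every species weighs as the Z in it: one Z.Q counts as two
- run time (larch): 80 s

1. which of these there is most of at the end, counted by the Z in it, larch (Z.Q / Z.L / Q / J / E)
2. which of these there is most of at the end, counted by the Z in it, alder (Z.Q / Z.L / Q / J / E)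
3. how much there is at the end of the one of these that leads, in percent of the Z charged: larch
4. how much there is at the end of the one of these that leads, in percent of the Z charged: alder

Build the flask up one process at a time. With Z → J alone, you have a time constant of 17.4 s, and nearly all of Z is J by 80 s.

Now add capture by L. Steps Z + L → Q and Z + L → Z.L together give Z a pseudo-first-order rate of 45.6 M⁻¹ s⁻¹ times [L]. With [L] held at the larch charge that is 0.228 s⁻¹, faster than the 0.0575 s⁻¹ of the first route, and J would shrink to 20.1%. A share s = 0.717 of what is captured becomes Z.L.

But capture is a closing window, since [L] does not stay at its charge. L decays at 0.187 s⁻¹, and Z consumes it as well, at 45.6 M⁻¹ s⁻¹ times [Z], where I take [Z] at half the Z charge as a rough mean. Z also leaves by its first route, so less of it remains to be captured. Summed, the window closes at 0.290 s⁻¹.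

In larch, the capture rate at the charge divided by the closing rate is 0.786; call this ratio the capture number N. In alder it is 1.89. I reckon the fraction exp(−N) as escaping capture and ending as J, and s(1 − exp(−N)) as Z.L. The two cross at N = ln(1 + 1/s) = 0.873, where control changes hands. In this reckoning the Q branch stays smaller than Z.L, for even doubled, as Z.Q counts, its share is less than s.

Larch lies below the crossing, so I commit to J at 45.6%. Alder lies above it, so there I commit to Z.L at 60.8%.

The forecast, noting that “L dies quickly”, gave J at 48% for larch and Z.L at 57% for alder.

The simulation gives J at 45.3% in larch and Z.L at 57.4% in alder.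

Larch is close to rest at 80 s, with L at 0% of its charge and Z at 0.30%. At 800 s, J in larch has gone from 45.3% to 45.6%, while Z.L reads 36.7% before and 36.7% after. The reckoning with N = 0.786 already books such leftover Z as J. Alder, with 0.053% of its Z left, shows J at 17.7% and, at 800 s, 17.8%.

Take the neighbour of alder charged with 0.0072 M of L, which is 3.60 equiv of L to Z. Its capture number is 1.13, above the crossing, so you expect Z.L to lead at 48.5% with J at 32.3%. The computed flask holds 45.9% Z.L and 32.8% J.

The numbers of this flask are assumed; what happens was integrated by code.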